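**Strategy.** Ring A is not taken from a phenol but built last. The C4a–C5 and C8–C8a bonds are formed together by a Diels–Alder reaction between a 1,1,3-trioxygenated silyl ketene acetal diene (C5–C8, prenyl already on C8) and a bromoalkynyl ketone (C4a≡C8a) that carries C2, C3 and ring B as an enantiopure acetonide. Loss of methanol aromatises the adduct, so one operation delivers 5-OH, 7-OMe, 8-prenyl and a C8a bromide in their final places. The feature exploited is the acylphloroglucinol pattern of ring A around C4a. The bromide then serves for closure of ring C (O1–C8a) by copper-catalysed O-arylation. The C3 stereocentre comes from desymmetrisation of a 2-arylglycerol.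

Key step: step 15

**Remarks on the chemistry**
- Chromanone numbering of the target (O1, C2, C3, C4, C4a, C5–C8, C8a; ring B primed) is used for all intermediates. "Prenyl" = 3-methylbut-2-en-1-yl. "ArB" = 2-methoxy-4-(methoxymethoxy)-3-prenylphenyl (ring B with its MOM ether).
- The target is (3S). From step 5 onward the quaternary carbon keeps one spatial arrangement; its descriptor changes between S and R only because the CIP priorities of its substituents change.
- In step 5 the enantiomer of the ligand that gives the (S)-monobenzoate is used.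
- Ring B is entered from commercial 4-bromo-3-methoxyphenol, which already has the bromide para to the hydroxyl and ortho to the methoxy group.
- The geometry at C1 of diene 25 is immaterial; the 3Z isomer (chain on the outside of the diene) is the reactive one.

**Route**

Step 1
Reactants: 1 4-bromo-3-methoxyphenol
Product: 2 1-bromo-2-methoxy-4-(methoxymethoxy)benzene
Conditions: NaH, MOMCl, DMF, 0 °C → rt
Reagents that add atoms: chloromethyl methyl ether, COCCl
Why: O-alkylation of the sodium phenoxide (Williamson ether synthesis) should give the MOM ether, which protects the 4'-oxygen and later directs metalation.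

Step 2
Reactants: 2 1-bromo-2-methoxy-4-(methoxymethoxy)benzene; 3 prenyl bromide
Product: 5 1-bromo-2-methoxy-4-(methoxymethoxy)-3-prenylbenzene, via aryllithium 4 (not isolated)
Conditions: LiN(i-Pr)2 (LDA), THF, −78 °C; CuBr·SMe2 (10 mol %), 3, −78 → 0 °C
Reagents that add atoms: none
Why: Directed ortho-metalation with a lithium amide, which does not exchange the bromide, should remove the most acidic proton (between the two oxygen substituents), and copper-catalysed SN2 allylation then places the prenyl group there.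

Step 3
Reactants: 5 1-bromo-2-methoxy-4-(methoxymethoxy)-3-prenylbenzene; 6 2,2-dimethyl-1,3-dioxan-5-one
Product: 8 5-ArB-2,2-dimethyl-1,3-dioxan-5-ol, via aryllithium 7 (not isolated)
Conditions: n-BuLi, THF, −78 °C; then 6, −78 → −20 °C; H2O
Reagents that add atoms: none
Why: Bromine–lithium exchange is faster than any deprotonation at −78 °C, and 1,2-addition of the aryllithium to the symmetrical ketone gives an achiral tertiary carbinol.

Step 4
Reactants: 8 5-ArB-2,2-dimethyl-1,3-dioxan-5-ol
Product: 9 2-ArB-propane-1,2,3-triol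
Conditions: AcOH–H2O–THF (3:1:1), 40 °C
Reagents that add atoms: none
Why: Acid-catalysed acetal hydrolysis of the six-membered isopropylidene acetal should be much faster than cleavage of the aryl MOM ether and frees the prochiral triol.

Step 5
Reactants: 9 2-ArB-propane-1,2,3-triol
Product: 10 (2S)-2-ArB-2,3-dihydroxypropyl benzoate
Conditions: CuCl2 (5 mol %), Ph-BOX [2,2-bis(4-phenyl-2-oxazolin-2-yl)propane] (5 mol %; ligand antipode chosen for (2S)-10), BzCl (1.05 equiv), Et3N, THF, 0 °C
Reagents that add atoms: benzoyl chloride, O=C(Cl)c1ccccc1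
Why: Copper–bisoxazoline-catalysed desymmetrising monobenzoylation: the triol binds copper as a 1,2-diol chelate through the tertiary hydroxyl and one of the two enantiotopic CH2OH groups, and the chiral ligand decides which bound primary oxygen is acylated, which sets the only stereocentre.

Step 6
Reactants: 10 (2S)-2-ArB-2,3-dihydroxypropyl benzoate
Product: 11 [(4S)-4-ArB-2,2-dimethyl-1,3-dioxolan-4-yl]methyl benzoate
Conditions: Me2C(OMe)2, PPTS (cat.), CH2Cl2, rt
Reagents that add atoms: 2,2-dimethoxypropane, COC(C)(C)OC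
Why: Acid-catalysed transacetalisation can engage only the remaining 1,2-diol (tertiary and primary hydroxyl) and gives the dioxolane without touching the stereocentre.

Step 7
Reactants: 11 [(4S)-4-ArB-2,2-dimethyl-1,3-dioxolan-4-yl]methyl benzoate
Product: 12 [(4R)-4-ArB-2,2-dimethyl-1,3-dioxolan-4-yl]methanol
Conditions: K2CO3 (cat.), MeOH, rt
Reagents that add atoms: none
Why: Base-catalysed transesterification removes the benzoate; no bond at the quaternary carbon is broken and no free hydroxyl is left to which the acyl group could migrate.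

Step 8
Reactants: 12 [(4R)-4-ArB-2,2-dimethyl-1,3-dioxolan-4-yl]methanol
Product: 13 (4S)-4-ArB-2,2-dimethyl-1,3-dioxolane-4-carbaldehyde
Conditions: Dess–Martin periodinane, NaHCO3, CH2Cl2, 0 °C → rt
Reagents that add atoms: none
Why: Dess–Martin oxidation of the hindered primary alcohol under buffered conditions gives an aldehyde that has no α-hydrogen and cannot epimerise; the prenyl alkene and MOM ether are inert.

Step 9
Reactants: 13 (4S)-4-ArB-2,2-dimethyl-1,3-dioxolane-4-carbaldehyde; 14 ethynyltrimethylsilane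
Product: 16 1-[(4S)-4-ArB-2,2-dimethyl-1,3-dioxolan-4-yl]-3-(trimethylsilyl)prop-2-yn-1-ol (both C1 epimers), via lithium acetylide 15 (not isolated)
Conditions: 14, n-BuLi, THF, −78 °C; then 13, −78 → −30 °C; H2O
Reagents that add atoms: none
Why: 1,2-Addition of the lithium acetylide to the non-enolisable aldehyde gives the propargylic alcohol; the new carbinol centre is uncontrolled and is removed in step 10.

Step 10
Reactants: 16 1-[(4S)-4-ArB-2,2-dimethyl-1,3-dioxolan-4-yl]-3-(trimethylsilyl)prop-2-yn-1-ol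
Product: 17 1-[(4S)-4-ArB-2,2-dimethyl-1,3-dioxolan-4-yl]-3-(trimethylsilyl)prop-2-yn-1-one
Conditions: Dess–Martin periodinane, NaHCO3, CH2Cl2, rt
Reagents that add atoms: none
Why: Dess–Martin oxidation of an activated propargylic alcohol to the ynone is fast and erases the transient stereocentre.

Step 11
Reactants: 17 1-[(4S)-4-ArB-2,2-dimethyl-1,3-dioxolan-4-yl]-3-(trimethylsilyl)prop-2-yn-1-one
Product: 18 3-bromo-1-[(4S)-4-ArB-2,2-dimethyl-1,3-dioxolan-4-yl]prop-2-yn-1-one
Conditions: NBS (1.05 equiv), AgNO3 (10 mol %), acetone, rt, dark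
Reagents that add atoms: N-bromosuccinimide, O=C1CCC(=O)N1Br
Why: Silver-catalysed desilylative bromination: AgNO3 turns the alkynylsilane into a silver acetylide that should be brominated by NBS much faster than NBS attacks the prenyl alkene or ring B.

Step 12
Reactants: 19 methyl acetoacetate; 3 prenyl bromide
Product: 21 methyl 7-methyl-3-oxooct-6-enoate, via dianion 20 (not isolated)
Conditions: NaH, THF, 0 °C; n-BuLi, 0 °C; 3, 0 °C → rt; H2O
Reagents that add atoms: none
Why: γ-Alkylation of the acetoacetate dianion: the more reactive terminal carbanion attacks prenyl bromide in an SN2 reaction.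

Step 13
Reactants: 21 methyl 7-methyl-3-oxooct-6-enoate
Product: 23 methyl (2E)-3-methoxy-7-methylocta-2,6-dienoate, via dimethyl ketal 22 (not isolated)
Conditions: HC(OMe)3, p-TsOH (cat.), rt; then distil
Reagents that add atoms: trimethyl orthoformate, COC(OC)OC
Why: Acid-catalysed ketalisation with the orthoformate followed by loss of methanol gives the conjugated (E)-β-methoxy enoate, the thermodynamically preferred enol ether.

Step 14
Reactants: 23 methyl (2E)-3-methoxy-7-methylocta-2,6-dienoate
Product: 25 (3Z)-1,3-dimethoxy-7-methyl-1-(trimethylsilyloxy)octa-1,3,6-triene, via lithium dienolate 24 (not isolated)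
Conditions: LiN(i-Pr)2 (LDA), THF, −78 °C; Me3SiCl, −78 °C → rt; filtered and used crude
Reagents that add atoms: chlorotrimethylsilane, C[Si](C)(C)Cl
Why: γ-Deprotonation of the vinylogous ester gives the extended dienolate, which is O-silylated at the ester oxygen to give the silyl ketene acetal diene.

Step 15
Reactants: 18 3-bromo-1-[(4S)-4-ArB-2,2-dimethyl-1,3-dioxolan-4-yl]prop-2-yn-1-one; 25 (3Z)-1,3-dimethoxy-7-methyl-1-(trimethylsilyloxy)octa-1,3,6-triene
Product: 27 [2-bromo-6-hydroxy-4-methoxy-3-prenylphenyl][(4S)-4-ArB-2,2-dimethyl-1,3-dioxolan-4-yl]methanone, via cycloadduct 26 (not isolated)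
Conditions: 25 (2 equiv), toluene, 0 °C → rt (60 °C if needed); then SiO2, CH2Cl2
Reagents that add atoms: none
Why: The electron-rich diene and the electron-poor bromoynone should combine in a concerted but asynchronous (4+2) cycloaddition in which the C8–C8a bond (diene terminus to the bromine-bearing β-carbon) runs ahead of the C4a–C5 bond (ketene acetal carbon to the α-carbon), and the 1,4-cyclohexadiene ketal 26 then loses the elements of methoxytrimethylsilane across C5 and C8 to give the phenol without an oxidant. The closest known reaction type is the Diels–Alder reaction with aromatisation of 1,1,3-trioxygenated silyloxy dienes with alkynyl ketones, together with the cycloadditions of 3-halopropiolates in which the halogen is retained. Ring A is the only ring closed, as a six-membered carbocycle in the (4+2) mode (in the stepwise limit a 6-exo-trig attack of the allenolate carbon C4a on the oxocarbenium carbon C5). No stereocentre is created in the product, the two sp3 centres of 26 vanish on aromatisation, and C3, which has no α-hydrogen and is held in the acetonide, is not touched. The step needs regioselectivity (C8 to C8a, not to C4a) and chemoselectivity for ring closure over loss of bromide by addition–elimination; the first follows from the matched polarisation of the partners (largest HOMO coefficient at C8 of the diene, largest LUMO coefficient at the β-carbon of the ynone), the second from working without Lewis acid in a non-polar solvent so that no free allenolate able to expel bromide is formed. The unactivated prenyl alkenes are not dienophiles under these conditions.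

Step 16
Reactants: 27 [2-bromo-6-hydroxy-4-methoxy-3-prenylphenyl][(4S)-4-ArB-2,2-dimethyl-1,3-dioxolan-4-yl]methanone
Product: 28 (2S)-1-(2-bromo-6-hydroxy-4-methoxy-3-prenylphenyl)-2-ArB-2,3-dihydroxypropan-1-one
Conditions: AcOH–H2O (4:1), 45 °C
Reagents that add atoms: none
Why: Acid-catalysed acetal hydrolysis frees the tertiary and primary hydroxyls, while the aryl MOM ether, the aryl bromide and both prenyl groups should survive aqueous acetic acid.

Step 17
Reactants: 28 (2S)-1-(2-bromo-6-hydroxy-4-methoxy-3-prenylphenyl)-2-ArB-2,3-dihydroxypropan-1-one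
Product: 29 (3S)-3,5-dihydroxy-7-methoxy-3-ArB-8-prenylchroman-4-one
Conditions: CuI (10 mol %), 1,10-phenanthroline (20 mol %), Cs2CO3, toluene, 80 °C
Reagents that add atoms: none
Why: Intramolecular Ullmann-type C–O coupling at monovalent copper: the primary alkoxide displaces the C8a bromide, which is activated by the ortho ketone and not deactivated by the meta oxygens, in a 6-exo closure of ring C, while the hindered tertiary hydroxyl, which could only form a five-membered ring, should not compete.

Step 18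
Reactants: 29 (3S)-3,5-dihydroxy-7-methoxy-3-ArB-8-prenylchroman-4-one
Product: 30 sophonorol F, (3S)-3,5-dihydroxy-3-(4-hydroxy-2-methoxy-3-prenylphenyl)-7-methoxy-8-prenylchroman-4-one
Conditions: HCl (3 M aq.), MeOH, 40 °C
Reagents that add atoms: none
Why: Acid-catalysed acetal exchange cleaves the aryl MOM ether to the 4'-phenol; the tertiary α-ketol has no pathway to dehydrate, and the prenyl groups should tolerate dilute acid at this temperature.

**Compound list**

1 | 4-bromo-3-methoxyphenol | COc1cc(O)ccc1Br | starting material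
2 | 1-bromo-2-methoxy-4-(methoxymethoxy)benzene | COCOc1ccc(Br)c(OC)c1 | intermediate
3 | prenyl bromide (1-bromo-3-methylbut-2-ene) | CC(C)=CCBr | starting material
4 | [3-bromo-2-methoxy-6-(methoxymethoxy)phenyl]lithium (not isolated) | [Li]c1c(OC)c(Br)ccc1OCOC | intermediate
5 | 1-bromo-2-methoxy-4-(methoxymethoxy)-3-prenylbenzene | COCOc1ccc(Br)c(OC)c1CC=C(C)C | intermediate
6 | 2,2-dimethyl-1,3-dioxan-5-one | CC1(C)OCC(=O)CO1 | starting material
7 | [2-methoxy-4-(methoxymethoxy)-3-prenylphenyl]lithium, ArB–Li (not isolated) | [Li]c1ccc(OCOC)c(CC=C(C)C)c1OC | intermediate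
8 | 5-ArB-2,2-dimethyl-1,3-dioxan-5-ol | CC1(C)OCC(O)(CO1)c1ccc(OCOC)c(CC=C(C)C)c1OC | intermediate
9 | 2-ArB-propane-1,2,3-triol | OCC(O)(CO)c1ccc(OCOC)c(CC=C(C)C)c1OC | intermediate
10 | (2S)-2-ArB-2,3-dihydroxypropyl benzoate | OC[C@@](O)(c1ccc(OCOC)c(CC=C(C)C)c1OC)COC(=O)c1ccccc1 | intermediate
11 | [(4S)-4-ArB-2,2-dimethyl-1,3-dioxolan-4-yl]methyl benzoate | CC1(C)OC[C@@](O1)(c1ccc(OCOC)c(CC=C(C)C)c1OC)COC(=O)c1ccccc1 | intermediate
12 | [(4R)-4-ArB-2,2-dimethyl-1,3-dioxolan-4-yl]methanol | CC1(C)OC[C@@](O1)(c1ccc(OCOC)c(CC=C(C)C)c1OC)CO | intermediate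
13 | (4S)-4-ArB-2,2-dimethyl-1,3-dioxolane-4-carbaldehyde | CC1(C)OC[C@@](O1)(c1ccc(OCOC)c(CC=C(C)C)c1OC)C=O | intermediate
14 | ethynyltrimethylsilane | C#C[Si](C)(C)C | starting material
15 | lithium (trimethylsilyl)acetylide (not isolated) | [Li]C#C[Si](C)(C)C | intermediate
16 | 1-[(4S)-4-ArB-2,2-dimethyl-1,3-dioxolan-4-yl]-3-(trimethylsilyl)prop-2-yn-1-ol, both C1 epimers | CC1(C)OC[C@@](O1)(c1ccc(OCOC)c(CC=C(C)C)c1OC)C(O)C#C[Si](C)(C)C | intermediate
17 | 1-[(4S)-4-ArB-2,2-dimethyl-1,3-dioxolan-4-yl]-3-(trimethylsilyl)prop-2-yn-1-one | CC1(C)OC[C@@](O1)(c1ccc(OCOC)c(CC=C(C)C)c1OC)C(=O)C#C[Si](C)(C)C | intermediate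
18 | 3-bromo-1-[(4S)-4-ArB-2,2-dimethyl-1,3-dioxolan-4-yl]prop-2-yn-1-one | CC1(C)OC[C@@](O1)(c1ccc(OCOC)c(CC=C(C)C)c1OC)C(=O)C#CBr | intermediate
19 | methyl acetoacetate | COC(=O)CC(C)=O | starting material
20 | methyl acetoacetate dianion, sodium lithium salt (not isolated) | [Na+].[Li+].COC([O-])=CC([O-])=C | intermediate
21 | methyl 7-methyl-3-oxooct-6-enoate | COC(=O)CC(=O)CCC=C(C)C | intermediate
22 | methyl 3,3-dimethoxy-7-methyloct-6-enoate (not isolated) | COC(=O)CC(OC)(OC)CCC=C(C)C | intermediate
23 | methyl (2E)-3-methoxy-7-methylocta-2,6-dienoate | COC(=O)/C=C(/OC)CCC=C(C)C | intermediate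
24 | lithium dienolate of 23 (not isolated) | COC(O[Li])=CC(OC)=CCC=C(C)C | intermediate
25 | (3Z)-1,3-dimethoxy-7-methyl-1-(trimethylsilyloxy)octa-1,3,6-triene | CO/C(O[Si](C)(C)C)=C/C(OC)=C/CC=C(C)C | intermediate
26 | [2-bromo-4,6-dimethoxy-3-prenyl-6-(trimethylsilyloxy)cyclohexa-1,4-dien-1-yl][(4S)-4-ArB-2,2-dimethyl-1,3-dioxolan-4-yl]methanone, mixture at the two ring sp3 carbons (not isolated) | CC1(C)OC[C@@](O1)(c1ccc(OCOC)c(CC=C(C)C)c1OC)C(=O)C1=C(Br)C(CC=C(C)C)C(OC)=CC1(OC)O[Si](C)(C)C | intermediate
27 | [2-bromo-6-hydroxy-4-methoxy-3-prenylphenyl][(4S)-4-ArB-2,2-dimethyl-1,3-dioxolan-4-yl]methanone | CC1(C)OC[C@@](O1)(c1ccc(OCOC)c(CC=C(C)C)c1OC)C(=O)c1c(O)cc(OC)c(CC=C(C)C)c1Br | intermediate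
28 | (2S)-1-(2-bromo-6-hydroxy-4-methoxy-3-prenylphenyl)-2-ArB-2,3-dihydroxypropan-1-one | OC[C@@](O)(c1ccc(OCOC)c(CC=C(C)C)c1OC)C(=O)c1c(O)cc(OC)c(CC=C(C)C)c1Br | intermediate
29 | (3S)-3,5-dihydroxy-7-methoxy-3-ArB-8-prenylchroman-4-one | COc1cc(O)c2c(c1CC=C(C)C)OC[C@@](O)(c1ccc(OCOC)c(CC=C(C)C)c1OC)C2=O | intermediate
30 | sophonorol F, (3S)-3,5-dihydroxy-3-(4-hydroxy-2-methoxy-3-prenylphenyl)-7-methoxy-8-prenylchroman-4-one | COc1cc(O)c2c(c1CC=C(C)C)OC[C@@](O)(c1ccc(O)c(CC=C(C)C)c1OC)C2=O | target

**Step count.** 18 steps in total. The longest linear sequence is 15 steps (steps 1–11 and 15–18, from 4-bromo-3-methoxyphenol); the diene branch is 3 steps (12–14).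

**Steps most likely to fail**

1. Step 15. After the first bond (C8–C8a) has begun to form, the intermediate may expel bromide (net alkynylation of the diene) or the diene may attack bromine instead of carbon, and the moisture-sensitive ketene acetal may be hydrolysed before it reacts.
Fallback, from aldehyde 13 to target 30: ring A is taken as a preformed arene, joined to 13 as an aryllithium, and ring C is closed by intramolecular SNAr on a fluoride. Commercial 3-fluoro-5-methoxyphenol (COc1cc(O)cc(F)c1) is silylated (TIPSCl, imidazole, DMF) to (3-fluoro-5-methoxyphenoxy)triisopropylsilane F1. n-BuLi at −78 °C lithiates the only unhindered activated position, between fluorine and methoxy, to give [2-fluoro-6-methoxy-4-(triisopropylsilyloxy)phenyl]lithium F2, which is prenylated (CuBr·SMe2 cat., 3) to [3-fluoro-5-methoxy-4-prenylphenoxy]triisopropylsilane F3. TBAF gives 3-fluoro-5-methoxy-4-prenylphenol F4, and NaH/MOMCl gives 1-fluoro-3-methoxy-5-(methoxymethoxy)-2-prenylbenzene F5. A second lithiation (n-BuLi, THF, −78 °C), now between fluorine and the MOM ether, gives [2-fluoro-4-methoxy-6-(methoxymethoxy)-3-prenylphenyl]lithium F6, which adds to 13 to give the carbinol [(4S)-4-ArB-2,2-dimethyl-1,3-dioxolan-4-yl][2-fluoro-4-methoxy-6-(methoxymethoxy)-3-prenylphenyl]methanol F7. Dess–Martin oxidation gives the 2-fluoroaryl ketone [(4S)-4-ArB-2,2-dimethyl-1,3-dioxolan-4-yl][2-fluoro-4-methoxy-6-(methoxymethoxy)-3-prenylphenyl]methanone F8. Aqueous acetic acid removes the acetonide to give (2S)-2-ArB-1-[2-fluoro-4-methoxy-6-(methoxymethoxy)-3-prenylphenyl]-2,3-dihydroxypropan-1-one F9. K2CO3 in DMF closes ring C by displacement of fluoride by the primary alkoxide to give (3S)-3-hydroxy-7-methoxy-5-(methoxymethoxy)-3-ArB-8-prenylchroman-4-one F10. HCl in methanol removes both MOM groups and gives 30.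

2. Step 17. The β-hydroxy ketone may lose formaldehyde by retro-aldol cleavage under carbonate at 80 °C, copper may insert only slowly into the doubly ortho-substituted C8a–Br bond, or the tertiary hydroxyl may compete for the aryl carbon.
Fallback, from 27 to target 30: the bond made in the ring closure is changed from O1–C8a to O1–C2, and the base-sensitive diol is unmasked only after the aryl carbon–oxygen bond exists. The chelated phenol of 27 is protected (NaH, MOMCl) to give [2-bromo-4-methoxy-6-(methoxymethoxy)-3-prenylphenyl][(4S)-4-ArB-2,2-dimethyl-1,3-dioxolan-4-yl]methanone F11, which has no enolisable or retro-aldol-prone position. Hydroxylation of the bromide with zerovalent palladium (Pd2(dba)3, t-BuXPhos, KOH, dioxane–H2O, 90 °C) gives the phenol [2-hydroxy-4-methoxy-6-(methoxymethoxy)-3-prenylphenyl][(4S)-4-ArB-2,2-dimethyl-1,3-dioxolan-4-yl]methanone F12. Aqueous acetic acid gives (2S)-2-ArB-2,3-dihydroxy-1-[2-hydroxy-4-methoxy-6-(methoxymethoxy)-3-prenylphenyl]propan-1-one F13. Mitsunobu cyclisation (PPh3, DIAD, THF, 0 °C) alkylates the C8a phenol with the primary alcohol to give the bis-MOM isoflavanone F10, which HCl in methanol converts to 30.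

3. Step 5. Discrimination between the enantiotopic CH2OH groups may be poor because the ortho-methoxy aryl group crowds the copper chelate, and the enantiomeric purity may erode through benzoyl migration between the primary hydroxyls.
Fallback, from 8 to 12: resolution replaces desymmetrisation. Acid (CSA cat., acetone, rt) equilibrates the 1,3-dioxane 8 to the more stable racemic dioxolane alcohol (4-ArB-2,2-dimethyl-1,3-dioxolan-4-yl)methanol F14. Esterification with (S)-2-methoxy-2-phenylacetic acid (DCC, DMAP, CH2Cl2) gives two diastereomeric esters, [(4S)-4-ArB-2,2-dimethyl-1,3-dioxolan-4-yl]methyl (2S)-2-methoxy-2-phenylacetate F15 and its (4R) diastereomer [(4R)-4-ArB-2,2-dimethyl-1,3-dioxolan-4-yl]methyl (2S)-2-methoxy-2-phenylacetate F16, which are separated by chromatography or crystallisation. Methanolysis of F15 (K2CO3, MeOH) returns 12.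

**Further compounds**

F1 | step 15 | (3-fluoro-5-methoxyphenoxy)triisopropylsilane | COc1cc(F)cc(O[Si](C(C)C)(C(C)C)C(C)C)c1
F2 | step 15 | [2-fluoro-6-methoxy-4-(triisopropylsilyloxy)phenyl]lithium | [Li]c1c(F)cc(O[Si](C(C)C)(C(C)C)C(C)C)cc1OC
F3 | step 15 | [3-fluoro-5-methoxy-4-prenylphenoxy]triisopropylsilane | COc1cc(O[Si](C(C)C)(C(C)C)C(C)C)cc(F)c1CC=C(C)C
F4 | step 15 | 3-fluoro-5-methoxy-4-prenylphenol | COc1cc(O)cc(F)c1CC=C(C)C
F5 | step 15 | 1-fluoro-3-methoxy-5-(methoxymethoxy)-2-prenylbenzene | COCOc1cc(F)c(CC=C(C)C)c(OC)c1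
F6 | step 15 | [2-fluoro-4-methoxy-6-(methoxymethoxy)-3-prenylphenyl]lithium | [Li]c1c(F)c(CC=C(C)C)c(OC)cc1OCOC
F7 | step 15 | [(4S)-4-ArB-2,2-dimethyl-1,3-dioxolan-4-yl][2-fluoro-4-methoxy-6-(methoxymethoxy)-3-prenylphenyl]methanol, both carbinol epimers | CC1(C)OC[C@@](O1)(c1ccc(OCOC)c(CC=C(C)C)c1OC)C(O)c1c(F)c(CC=C(C)C)c(OC)cc1OCOC
F8 | step 15 | [(4S)-4-ArB-2,2-dimethyl-1,3-dioxolan-4-yl][2-fluoro-4-methoxy-6-(methoxymethoxy)-3-prenylphenyl]methanone | CC1(C)OC[C@@](O1)(c1ccc(OCOC)c(CC=C(C)C)c1OC)C(=O)c1c(F)c(CC=C(C)C)c(OC)cc1OCOC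
F9 | step 15 | (2S)-2-ArB-1-[2-fluoro-4-methoxy-6-(methoxymethoxy)-3-prenylphenyl]-2,3-dihydroxypropan-1-one | OC[C@@](O)(c1ccc(OCOC)c(CC=C(C)C)c1OC)C(=O)c1c(F)c(CC=C(C)C)c(OC)cc1OCOC
F10 | step 15 | (3S)-3-hydroxy-7-methoxy-5-(methoxymethoxy)-3-ArB-8-prenylchroman-4-one | COc1cc(OCOC)c2c(c1CC=C(C)C)OC[C@@](O)(c1ccc(OCOC)c(CC=C(C)C)c1OC)C2=O
F11 | step 17 | [2-bromo-4-methoxy-6-(methoxymethoxy)-3-prenylphenyl][(4S)-4-ArB-2,2-dimethyl-1,3-dioxolan-4-yl]methanone | CC1(C)OC[C@@](O1)(c1ccc(OCOC)c(CC=C(C)C)c1OC)C(=O)c1c(OCOC)cc(OC)c(CC=C(C)C)c1Br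
F12 | step 17 | [2-hydroxy-4-methoxy-6-(methoxymethoxy)-3-prenylphenyl][(4S)-4-ArB-2,2-dimethyl-1,3-dioxolan-4-yl]methanone | CC1(C)OC[C@@](O1)(c1ccc(OCOC)c(CC=C(C)C)c1OC)C(=O)c1c(OCOC)cc(OC)c(CC=C(C)C)c1O
F13 | step 17 | (2S)-2-ArB-2,3-dihydroxy-1-[2-hydroxy-4-methoxy-6-(methoxymethoxy)-3-prenylphenyl]propan-1-one | OC[C@@](O)(c1ccc(OCOC)c(CC=C(C)C)c1OC)C(=O)c1c(OCOC)cc(OC)c(CC=C(C)C)c1O
F14 | step 5 | racemic (4-ArB-2,2-dimethyl-1,3-dioxolan-4-yl)methanol | CC1(C)OCC(CO)(O1)c1ccc(OCOC)c(CC=C(C)C)c1OC
F15 | step 5 | [(4S)-4-ArB-2,2-dimethyl-1,3-dioxolan-4-yl]methyl (2S)-2-methoxy-2-phenylacetate | CC1(C)OC[C@@](O1)(c1ccc(OCOC)c(CC=C(C)C)c1OC)COC(=O)[C@@H](OC)c1ccccc1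
F16 | step 5 | [(4R)-4-ArB-2,2-dimethyl-1,3-dioxolan-4-yl]methyl (2S)-2-methoxy-2-phenylacetate | CC1(C)OC[C@](O1)(c1ccc(OCOC)c(CC=C(C)C)c1OC)COC(=O)[C@@H](OC)c1ccccc1
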